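The route rests on cutting the bond between C6 of the 1,2-dioxane ring (O1, O2, C3–C6) and the first carbon of the two-carbon tether to decalin C9, with the tether carried as an alkyne. In one operation the key step joins a decalin alkynyltrifluoroborate to the cyclic peroxycarbenium ion formed from a 6-methoxy-6-methyl-1,2-dioxane that already bears the C3 propanoate, and creates the fully substituted peroxide carbon C6. It exploits the cis relation between the C6 tether and the C3 propanoate, which is what axial attack on the half-chair cation delivers. The precursors are an enantiopure drim-7-ene-type alkynylborate from (S)-carvone and a peroxyketal ester from methyl levulinate; diimide then saturates the alkyne.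

Key step: step 21

Assumption: (−)-Ipc2BOMe is the reagent made from (+)-α-pinene; the peroxyketal carbon of 26–30 is carried as an epimer mixture because it becomes planar in step 21; anions formed by simple deprotonation of numbered compounds (enolates, acetylides, peroxide anions) count as part of the conditions.
Numbering: decalin atoms carry drimane numbers (C4 gem-dimethyl, C5 and C10 ring fusion, C8 methyl-bearing, C9 chain-bearing; "11-nordrimane" is this decalin without a carbon substituent on C9). 5-H is anti to the 10-methyl throughout.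

Step 1
Reactants: 1 3-(trimethylsilyl)prop-2-yn-1-ol
Product: 2 (Z)-3-(trimethylsilyl)prop-2-en-1-ol
Conditions: H2 (1 atm), Pd/CaCO3 poisoned with Pb(OAc)2, quinoline, hexane, rt
Reagents that add atoms: none
Why: Lindlar-type semihydrogenation, in which syn delivery of hydrogen on the poisoned palladium surface should give the Z-alkene and quinoline should stop over-reduction.

Step 2
Reactants: 2 (Z)-3-(trimethylsilyl)prop-2-en-1-ol
Product: 3 (Z)-(3-bromoprop-1-enyl)trimethylsilane
Conditions: CBr4, PPh3, CH2Cl2, 0 °C
Reagents that add atoms: carbon tetrabromide BrC(Br)(Br)Br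
Why: Appel reaction, which converts the primary allylic alcohol into the bromide through an alkoxyphosphonium ion under neutral conditions so that the Z-vinylsilane geometry is kept.

Step 3
Reactants: 4 (S)-(+)-carvone
Product: 5 (5S)-6-methylcarvone (mixture of C6 epimers)
Conditions: LiN(iPr)2, THF, −78 °C; CH3I, −78 to 0 °C
Reagents that add atoms: iodomethane CI
Why: Kinetic α'-enolate alkylation of the cross-conjugated enone, whose new C6 centre need not be controlled because it is re-enolised in step 4.

Step 4
Reactants: 5 (5S)-6-methylcarvone; 3 (Z)-(3-bromoprop-1-enyl)trimethylsilane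
Product: 6 (5R,6R)-2,6-dimethyl-5-isopropenyl-6-[(Z)-3-(trimethylsilyl)prop-2-enyl]cyclohex-2-enone
Conditions: LiN(iPr)2, THF, −78 to 0 °C; 3, DMPU, −78 °C to rt
Reagents that add atoms: none
Why: Second α'-enolate alkylation, in which the allylic bromide should approach the tetrasubstituted enolate anti to the neighbouring isopropenyl group and so set the quaternary carbon (future C10) with methyl cis and silylallyl trans to isopropenyl.

Step 5
Reactants: 6 (5R,6R)-2,6-dimethyl-5-isopropenyl-6-[(Z)-3-(trimethylsilyl)prop-2-enyl]cyclohex-2-enone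
Product: 7 (5R,10R)-11-nordrima-2,7-dien-9-one (trans-fused dienone)
Conditions: CF3CO2H, CH2Cl2, 0 °C
Reagents that add atoms: none
Why: Vinylsilane-terminated cation-olefin cyclization, in which Markovnikov protonation of the isopropenyl group gives a tertiary cation that is captured 6-endo at the silicon-bearing carbon (β-silyl cation) through a diequatorial chair-like closure, so that loss of silicon leaves the C2=C3 alkene and the trans ring fusion follows from the two centres set before.

Step 6
Reactants: 7 (5R,10R)-11-nordrima-2,7-dien-9-one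
Product: 8 (5R,10R)-11-nordrim-7-en-9-one
Conditions: H2 (1 atm), RhCl(PPh3)3 (5 mol %), benzene/EtOH, rt
Reagents that add atoms: none
Why: Homogeneous hydrogenation with RhCl(PPh3)3, which should reduce the cis-disubstituted ring A alkene and leave the trisubstituted conjugated enone alone.

Step 7
Reactants: 8 (5R,10R)-11-nordrim-7-en-9-one; 9 ethynyltrimethylsilane
Product: 10 (5R,10R)-9-[(trimethylsilyl)ethynyl]-11-nordrim-7-en-9-ol (C9 epimers)
Conditions: 9, nBuLi, THF, −78 °C; CeCl3; then 8, −78 to 0 °C
Reagents that add atoms: none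
Why: 1,2-Addition of an organocerium acetylide, a slim and weakly basic nucleophile that should add to the hindered C9 carbonyl without γ-deprotonation, the carbinol configuration being erased in step 8.

Step 8
Reactants: 10 (5R,10R)-9-[(trimethylsilyl)ethynyl]-11-nordrim-7-en-9-ol
Product: 11 (5R,10R)-9-[(trimethylsilyl)ethynyl]-11-nordrim-8-en-7-one
Conditions: [C5H5NH][CrO3Cl], 4 Å molecular sieves, CH2Cl2, rt
Reagents that add atoms: pyridinium chlorochromate [O-][Cr](=O)(=O)Cl.c1cc[nH+]cc1
Why: Babler–Dauben oxidative transposition, in which the tertiary allylic chromate ester undergoes a [3,3]-shift to C7 and is oxidised there, moving oxygen to C7 and the alkene to C8=C9.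

Step 9
Reactants: 11 (5R,10R)-9-[(trimethylsilyl)ethynyl]-11-nordrim-8-en-7-one
Product: 12 tosylhydrazone of 11
Conditions: TsNHNH2, AcOH (cat.), EtOH, 50 °C
Reagents that add atoms: 4-methylbenzenesulfonyl hydrazide Cc1ccc(cc1)S(=O)(=O)NN
Why: Acid-catalysed condensation of the unhindered C7 ketone with tosylhydrazide, which should leave the silylalkyne untouched.

Step 10
Reactants: 12 tosylhydrazone of 11
Product: 15 (5R,9S,10R)-9-[(trimethylsilyl)ethynyl]-11-nordrim-7-ene (9-H syn to 10-CH3), via allylic N-tosylhydrazine 13 (not isolated), via allylic diazene 14 (not isolated)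
Conditions: catecholborane, CHCl3, 0 °C; NaOAc·3H2O, 60 °C
Reagents that add atoms: none
Why: Reductive 1,3-transposition of a conjugated tosylhydrazone, in which catecholborane should deliver hydride to C7 along the axial trajectory on the face anti to the 10-methyl, acetate then expels sulfinate from 13 to give diazene 14 with nitrogen syn to the 10-methyl, and retro-ene loss of N2 transfers hydrogen suprafacially to C9 on that face, setting C9 (9-H syn to 10-CH3, alkyne anti) and moving the alkene to C7=C8, as in the known conversion of steroidal 4-en-3-one tosylhydrazones into 5β-3-enes.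

Step 11
Reactants: 15 (5R,9S,10R)-9-[(trimethylsilyl)ethynyl]-11-nordrim-7-ene
Product: 16 (5R,9S,10R)-9-ethynyl-11-nordrim-7-ene
Conditions: K2CO3, MeOH, rt
Reagents that add atoms: none
Why: Methanolysis of the C(sp)–Si bond with carbonate, which is mild enough not to isomerise the skipped enyne or epimerise C9.

Step 12
Reactants: 16 (5R,9S,10R)-9-ethynyl-11-nordrim-7-ene
Product: 18 potassium trifluoro{[(5R,9S,10R)-11-nordrim-7-en-9-yl]ethynyl}borate (fragment 1), via lithium alkynyltrimethoxyborate 17 (not isolated)
Conditions: nBuLi, THF, −78 °C; B(OMe)3, −78 to −20 °C; KHF2, H2O, 0 °C to rt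
Reagents that add atoms: trimethyl borate COB(OC)OC; potassium hydrogen difluoride [K+].F[H-]F
Why: Selective deprotonation of the terminal alkyne (far more acidic than the allylic-propargylic C9–H), borylation and fluoride exchange, the standard preparation of crystalline potassium alkynyltrifluoroborates.

Step 13
Reactants: 19 methyl levulinate
Product: 20 methyl 4,4-dimethoxypentanoate
Conditions: HC(OMe)3, TsOH·H2O (cat.), MeOH, rt
Reagents that add atoms: trimethyl orthoformate COC(OC)OC; methanol CO
Why: Acid-catalysed ketalisation with orthoformate as water scavenger, which protects the ketone and installs the later leaving group of the peroxyketal.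

Step 14
Reactants: 20 methyl 4,4-dimethoxypentanoate
Product: 21 4,4-dimethoxypentanal
Conditions: iBu2AlH, CH2Cl2, −78 °C; aqueous potassium sodium tartrate
Reagents that add atoms: none
Why: Partial ester reduction with iBu2AlH, which should stop at the tetrahedral aluminium hemiacetal at −78 °C and release the aldehyde on work-up while the ketal stays inert.

Step 15
Reactants: 21 4,4-dimethoxypentanal; 22 cis-but-2-ene
Product: 24 (3R,4R)-7,7-dimethoxy-3-methyloct-1-en-4-ol (syn), via (Z)-crotylbis(isopinocampheyl)borane 23 (not isolated)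
Conditions: 22, KOtBu, nBuLi, THF, −78 to −45 °C; (−)-Ipc2BOMe, −78 °C; BF3·OEt2; 21, −78 °C; NaOH, H2O2, 0 °C to rt
Reagents that add atoms: none
Why: Asymmetric crotylboration through a closed chair (Zimmerman–Traxler-type) transition state, in which the Z geometry of 23 gives the syn adduct and the isopinocampheyl groups from (+)-α-pinene select the aldehyde face that leads to the (3R,4R) alcohol.

Step 16
Reactants: 24 (3R,4R)-7,7-dimethoxy-3-methyloct-1-en-4-ol
Product: 25 (3R,4R)-7,7-dimethoxy-3-methyloct-1-en-4-yl methanesulfonate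
Conditions: CH3SO2Cl, Et3N, CH2Cl2, 0 °C
Reagents that add atoms: methanesulfonyl chloride CS(=O)(=O)Cl
Why: Sulfonylation of the secondary alcohol with retention under basic conditions, which also prevents acid-induced cyclisation of the γ-hydroxy ketal.

Step 17
Reactants: 25 (3R,4R)-7,7-dimethoxy-3-methyloct-1-en-4-yl methanesulfonate
Product: 26 (3R,4R)-7-hydroperoxy-7-methoxy-3-methyloct-1-en-4-yl methanesulfonate (C7 epimers)
Conditions: urea·H2O2, Sc(OTf)3 (cat.), MeOH, 0 °C to rt
Reagents that add atoms: urea–hydrogen peroxide adduct NC(N)=O.OO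
Why: Lewis acid-catalysed perhydrolysis (transketalisation) of the dimethyl ketal through its oxocarbenium ion, in which methanol as solvent should hold the exchange at one methoxy group and suppress the gem-dihydroperoxide.

Step 18
Reactants: 26 (3R,4R)-7-hydroperoxy-7-methoxy-3-methyloct-1-en-4-yl methanesulfonate
Product: 27 (3S)-3-[(2R)-but-3-en-2-yl]-6-methoxy-6-methyl-1,2-dioxane (C6 epimers)
Conditions: KOtBu (1.0 equiv), 18-crown-6, THF, 0 °C
Reagents that add atoms: none
Why: Intramolecular hydroperoxide alkylation, a 6-exo-tet SN2 displacement of the secondary mesylate by the peroxy anion that inverts the carbinol carbon and so sets dioxane C3.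

Step 19
Reactants: 27 (3S)-3-[(2R)-but-3-en-2-yl]-6-methoxy-6-methyl-1,2-dioxane
Product: 29 (2S)-2-[(3S)-6-methoxy-6-methyl-1,2-dioxan-3-yl]propanoic acid, via aldehyde 28 (not isolated)
Conditions: O3, MeCN/H2O (10:1), 0 °C; then NaClO2, H2O, 0 °C to rt
Reagents that add atoms: ozone [O-][O+]=O; sodium chlorite [Na+].[O-]Cl=O
Why: Ozonolysis in aqueous acetonitrile, where water traps the carbonyl oxide and gives the aldehyde directly, telescoped with a Pinnick-type chlorite oxidation, a sequence that is independent of the direction of ozonide cleavage, leaves the dialkyl peroxide alone and is non-basic so that the α-stereocentre is kept.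

Step 20
Reactants: 29 (2S)-2-[(3S)-6-methoxy-6-methyl-1,2-dioxan-3-yl]propanoic acid
Product: 30 methyl (2S)-2-[(3S)-6-methoxy-6-methyl-1,2-dioxan-3-yl]propanoate (fragment 2)
Conditions: Me3SiCHN2, MeOH/toluene, 0 °C
Reagents that add atoms: trimethylsilyldiazomethane C[Si](C)(C)C=[N+]=[N-]
Why: Esterification with trimethylsilyldiazomethane, which is neutral and therefore avoids epimerisation or β-elimination of the β-peroxy acid.

Step 21
Reactants: 18 potassium trifluoro{[(5R,9S,10R)-11-nordrim-7-en-9-yl]ethynyl}borate; 30 methyl (2S)-2-[(3S)-6-methoxy-6-methyl-1,2-dioxan-3-yl]propanoate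
Product: 33 methyl (2S)-2-[(3S,6R)-6-methyl-6-{[(5R,9S,10R)-11-nordrim-7-en-9-yl]ethynyl}-1,2-dioxan-3-yl]propanoate, via alkynyldifluoroborane 31 (not isolated), via peroxycarbenium ion 32 (not isolated)
Conditions: BF3·OEt2 (3 equiv), CH2Cl2, −78 to −30 °C
Reagents that add atoms: none
Why: Proposed new method: BF3·OEt2 should take fluoride from 18 to give alkynyldifluoroborane 31, which abstracts methoxide from C6 of either epimer of 30 to give the methyl-stabilised six-membered peroxycarbenium ion 32, and the resulting alkynyl(methoxy)borate transfers its alkynyl group to C6 to form the C6–C(sp) bond; the closest known reaction types are Lewis acid-mediated substitutions of 3-alkoxy-1,2-dioxolanes and 3-alkoxy-1,2-dioxanes by allylsilanes and silyl ketene acetals (which also build fully substituted peroxide carbons) and BF3-promoted additions of potassium alkynyltrifluoroborates to acetals. No ring is closed, the step being an intermolecular addition to a cyclic tertiary cation. The new stereocentre C6 is controlled by the C3 substituent: 32 should adopt a half-chair with the C3 propanoate pseudo-equatorial, and the slim sp nucleophile should enter along the axial trajectory that leads directly to a chair, so that the alkyne ends axial and cis to the C3 substituent and the methyl equatorial (6R here, 6S in the target, by priority change only). The step needs ionisation of methoxide in preference to O–O heterolysis and alkynyl transfer in preference to attack by the C7=C8 alkene. The mild non-reducing Lewis acid at low temperature and the high nucleophilicity of the alkynyl–boron bond should secure this, and the non-basic medium spares the ester α-centre and C9.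

Step 22
Reactants: 33 methyl (2S)-2-[(3S,6R)-6-methyl-6-{[(5R,9S,10R)-11-nordrim-7-en-9-yl]ethynyl}-1,2-dioxan-3-yl]propanoate
Product: 34 methyl (2S)-2-[(3S,6S)-6-methyl-6-{2-[(5R,9S,10R)-11-nordrim-7-en-9-yl]ethyl}-1,2-dioxan-3-yl]propanoate (target CNP0124238.2)
Conditions: KO2CN=NCO2K (excess, in portions), AcOH, MeOH/CH2Cl2, 0 °C to rt
Reagents that add atoms: none
Why: Diimide reduction, a concerted syn transfer of hydrogen that should saturate the alkyne through the cis-alkene while the O–O bond, the ester and the hindered trisubstituted C7=C8 alkene do not react and no stereocentre is touched.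

Compound list
1 | 3-(trimethylsilyl)prop-2-yn-1-ol | C[Si](C)(C)C#CCO | starting material
2 | (Z)-3-(trimethylsilyl)prop-2-en-1-ol | C[Si](C)(C)/C=C\CO | intermediate
3 | (Z)-(3-bromoprop-1-enyl)trimethylsilane | C[Si](C)(C)/C=C\CBr | intermediate
4 | (S)-(+)-carvone | CC1=CC[C@@H](CC1=O)C(C)=C | starting material
5 | (5S)-6-methylcarvone, mixture of C6 epimers | O=C1C(C)=CC[C@H](C(C)=C)C1C | intermediate
6 | (5R,6R)-2,6-dimethyl-5-isopropenyl-6-[(Z)-3-(trimethylsilyl)prop-2-enyl]cyclohex-2-enone, silylallyl trans to isopropenyl | O=C1C(C)=CC[C@H](C(C)=C)[C@@]1(C)C/C=C\[Si](C)(C)C | intermediate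
7 | (5R,10R)-11-nordrima-2,7-dien-9-one, trans-fused | O=C1C(C)=CC[C@@H]2C(C)(C)C=CC[C@]21C | intermediate
8 | (5R,10R)-11-nordrim-7-en-9-one | O=C1C(C)=CC[C@@H]2C(C)(C)CCC[C@]21C | intermediate
9 | ethynyltrimethylsilane | C#C[Si](C)(C)C | starting material
10 | (5R,10R)-9-[(trimethylsilyl)ethynyl]-11-nordrim-7-en-9-ol, C9 epimers | C[Si](C)(C)C#CC1(O)C(C)=CC[C@@H]2C(C)(C)CCC[C@]21C | intermediate
11 | (5R,10R)-9-[(trimethylsilyl)ethynyl]-11-nordrim-8-en-7-one | O=C1C[C@@H]2C(C)(C)CCC[C@@]2(C)C(C#C[Si](C)(C)C)=C1C | intermediate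
12 | tosylhydrazone of 11 | Cc1ccc(cc1)S(=O)(=O)NN=C1C[C@@H]2C(C)(C)CCC[C@@]2(C)C(C#C[Si](C)(C)C)=C1C | intermediate
13 | (7R)-allylic N-tosylhydrazine, nitrogen on C7 syn to 10-CH3 | Cc1ccc(cc1)S(=O)(=O)NN[C@@H]1C[C@@H]2C(C)(C)CCC[C@@]2(C)C(C#C[Si](C)(C)C)=C1C | intermediate
14 | (7R)-allylic diazene, nitrogen on C7 syn to 10-CH3 | N=N[C@@H]1C[C@@H]2C(C)(C)CCC[C@@]2(C)C(C#C[Si](C)(C)C)=C1C | intermediate
15 | (5R,9S,10R)-9-[(trimethylsilyl)ethynyl]-11-nordrim-7-ene, 9-H syn to 10-CH3 | C[Si](C)(C)C#C[C@H]1C(C)=CC[C@@H]2C(C)(C)CCC[C@]21C | intermediate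
16 | (5R,9S,10R)-9-ethynyl-11-nordrim-7-ene | C#C[C@H]1C(C)=CC[C@@H]2C(C)(C)CCC[C@]21C | intermediate
17 | lithium trimethoxy{[(5R,9S,10R)-11-nordrim-7-en-9-yl]ethynyl}borate | [Li+].CO[B-](OC)(OC)C#C[C@H]1C(C)=CC[C@@H]2C(C)(C)CCC[C@]21C | intermediate
18 | potassium trifluoro{[(5R,9S,10R)-11-nordrim-7-en-9-yl]ethynyl}borate (fragment 1) | [K+].F[B-](F)(F)C#C[C@H]1C(C)=CC[C@@H]2C(C)(C)CCC[C@]21C | intermediate
19 | methyl levulinate | CC(=O)CCC(=O)OC | starting material
20 | methyl 4,4-dimethoxypentanoate | COC(=O)CCC(C)(OC)OC | intermediate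
21 | 4,4-dimethoxypentanal | O=CCCC(C)(OC)OC | intermediate
22 | cis-but-2-ene | C/C=C\C | starting material
23 | (Z)-but-2-enylbis(isopinocampheyl)borane, isopinocampheyl groups from (+)-α-pinene | C/C=C\CB([C@@H]1C[C@@H]2C[C@H]([C@H]1C)C2(C)C)[C@@H]1C[C@@H]2C[C@H]([C@H]1C)C2(C)C | intermediate
24 | (3R,4R)-7,7-dimethoxy-3-methyloct-1-en-4-ol, syn | C=C[C@@H](C)[C@H](O)CCC(C)(OC)OC | intermediate
25 | (3R,4R)-7,7-dimethoxy-3-methyloct-1-en-4-yl methanesulfonate | C=C[C@@H](C)[C@H](OS(C)(=O)=O)CCC(C)(OC)OC | intermediate
26 | (3R,4R)-7-hydroperoxy-7-methoxy-3-methyloct-1-en-4-yl methanesulfonate, C7 epimers | C=C[C@@H](C)[C@H](OS(C)(=O)=O)CCC(C)(OC)OO | intermediate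
27 | (3S)-3-[(2R)-but-3-en-2-yl]-6-methoxy-6-methyl-1,2-dioxane, C6 epimers | C=C[C@@H](C)[C@@H]1CCC(C)(OC)OO1 | intermediate
28 | (2S)-2-[(3S)-6-methoxy-6-methyl-1,2-dioxan-3-yl]propanal | O=C[C@@H](C)[C@@H]1CCC(C)(OC)OO1 | intermediate
29 | (2S)-2-[(3S)-6-methoxy-6-methyl-1,2-dioxan-3-yl]propanoic acid | OC(=O)[C@@H](C)[C@@H]1CCC(C)(OC)OO1 | intermediate
30 | methyl (2S)-2-[(3S)-6-methoxy-6-methyl-1,2-dioxan-3-yl]propanoate (fragment 2) | COC(=O)[C@@H](C)[C@@H]1CCC(C)(OC)OO1 | intermediate
31 | difluoro{[(5R,9S,10R)-11-nordrim-7-en-9-yl]ethynyl}borane | FB(F)C#C[C@H]1C(C)=CC[C@@H]2C(C)(C)CCC[C@]21C | intermediate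
32 | cyclic peroxycarbenium ion, (3S)-3-[(2S)-1-methoxy-1-oxopropan-2-yl]-6-methyl-4,5-dihydro-3H-1,2-dioxin-1-ium | COC(=O)[C@@H](C)[C@@H]1CCC(C)=[O+]O1 | intermediate
33 | methyl (2S)-2-[(3S,6R)-6-methyl-6-{[(5R,9S,10R)-11-nordrim-7-en-9-yl]ethynyl}-1,2-dioxan-3-yl]propanoate, alkyne cis to the C3 substituent | COC(=O)[C@@H](C)[C@@H]1CC[C@](C)(C#C[C@H]2C(C)=CC[C@@H]3C(C)(C)CCC[C@]32C)OO1 | intermediate
34 | methyl (2S)-2-[(3S,6S)-6-methyl-6-{2-[(5R,9S,10R)-11-nordrim-7-en-9-yl]ethyl}-1,2-dioxan-3-yl]propanoate, CNP0124238.2 | COC(=O)[C@@H](C)[C@@H]1CC[C@](C)(CC[C@H]2C(C)=CC[C@@H]3C(C)(C)CCC[C@]32C)OO1 | target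

Total step count: 22.
Longest linear sequence: 13 steps (1 → 2 → 3 → 6 → 7 → 8 → 10 → 11 → 12 → 15 → 16 → 18 → 33 → 34); the peroxide branch from 19 takes 10 steps to 34.

Steps most likely to fail

1. Step 21 (proposed new method). What may go wrong: heterolysis of the O–O bond or proton loss from the peroxycarbenium ion may outrun the alkynyl transfer, the transfer may be too slow at the fully substituted carbon, the propargylic peroxide product may re-ionise, or facial selectivity at C6 may be poor. The fallback installs the peroxide last on a finished carbon chain by known radical hydroperoxidation and oxa-Michael closure; it sets out from alkyne 16 and aldehyde 21 and comes back at target 34. Semihydrogenation of 16 (H2, Pd/CaCO3 poisoned with Pb(OAc)2, quinoline) would give (5R,9S,10R)-9-vinyl-11-nordrim-7-ene F1. Wittig reaction of 21 with Ph3P=C(CH3)CO2CH3 would give methyl (E)-6,6-dimethoxy-2-methylhept-2-enoate F2, aqueous acid would free methyl (E)-2-methyl-6-oxohept-2-enoate F3, and kinetic enolisation (KN(SiMe3)2, −78 °C) followed by PhNTf2 would give the terminal enol triflate F4. Hydroboration of the vinyl group of F1 with 9-borabicyclo[3.3.1]nonane would give the B-alkyl borane F5, which would be coupled in the same flask with F4 (Suzuki–Miyaura, PdCl2(dppf), K3PO4) to the 1,1-disubstituted alkene F6. Isayama–Mukaiyama peroxidation (Co(acac)2, Et3SiH, O2) should act on the 1,1-disubstituted alkene in preference to the hindered ring alkene and the enoate and give the tertiary triethylsilyl peroxide F7. Bu4NF would free the tertiary hydroperoxide F8, and Et2NH in CF3CH2OH would close the 1,2-dioxane by 6-exo oxa-Michael addition to give 34 together with its diastereomers at C6, C3 and the propanoate α-carbon, to be separated by chromatography. This detour is longer and gives up stereocontrol at the three dioxane-side centres.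

2. Step 18. What may go wrong: E2 elimination of the mesylate towards the conjugated diene, or base-induced breakdown of the hydroperoxyketal anion, may compete with the 6-exo displacement at a β-branched secondary carbon. The fallback forms the C3–O bond first and closes the ring at the ketal carbon under acid; it sets out from mesylate 25 and comes back at 27. Displacement of the mesylate of 25 by 2-methoxyprop-2-yl hydroperoxide (CsOH·H2O, DMF) with inversion would give the monoperoxyketal (3R,4S)-7,7-dimethoxy-4-[(2-methoxypropan-2-yl)peroxy]-3-methyloct-1-ene F9. Catalytic TsOH in methanol would then remove the 2-methoxyprop-2-yl group, and the freed secondary hydroperoxide would attack the oxocarbenium ion of the dimethyl ketal (6-exo transketalisation) to give 27.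

3. Step 10. What may go wrong: insufficient facial selectivity in the hydride delivery to the hydrazone, which would erode the configuration at C9. The fallback sets C7 by reagent control and inverts it; it sets out from enynone 11 and comes back at 15. Corey–Bakshi–Shibata reduction of 11 with (R)-2-methyl-CBS-oxazaborolidine and catecholborane would give the (7S)-allylic alcohol F10 (OH anti to the 10-methyl). Mitsunobu reaction with 2-nitrobenzenesulfonyl hydrazide (PPh3, diethyl azodicarboxylate, −30 °C) would invert C7 and give the N-allyl sulfonylhydrazine F11, which on warming loses 2-nitrobenzenesulfinic acid to give the same diazene 14 and hence 15.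

Further compounds
F1 | step 21 | (5R,9S,10R)-9-vinyl-11-nordrim-7-ene | C=C[C@H]1C(C)=CC[C@@H]2C(C)(C)CCC[C@]21C
F2 | step 21 | methyl (E)-6,6-dimethoxy-2-methylhept-2-enoate | COC(=O)/C(C)=C/CCC(C)(OC)OC
F3 | step 21 | methyl (E)-2-methyl-6-oxohept-2-enoate | COC(=O)/C(C)=C/CCC(C)=O
F4 | step 21 | methyl (E)-2-methyl-6-(trifluoromethylsulfonyloxy)hepta-2,6-dienoate | COC(=O)/C(C)=C/CCC(=C)OS(=O)(=O)C(F)(F)F
F5 | step 21 | 9-{2-[(5R,9S,10R)-11-nordrim-7-en-9-yl]ethyl}-9-borabicyclo[3.3.1]nonane | C(C[C@H]1C(C)=CC[C@@H]2C(C)(C)CCC[C@]21C)B1C2CCCC1CCC2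
F6 | step 21 | methyl (E)-2-methyl-6-methylidene-8-[(5R,9S,10R)-11-nordrim-7-en-9-yl]oct-2-enoate | COC(=O)/C(C)=C/CCC(=C)CC[C@H]1C(C)=CC[C@@H]2C(C)(C)CCC[C@]21C
F7 | step 21 | methyl (E)-2,6-dimethyl-8-[(5R,9S,10R)-11-nordrim-7-en-9-yl]-6-(triethylsilylperoxy)oct-2-enoate, C6 epimers | COC(=O)/C(C)=C/CCC(C)(OO[Si](CC)(CC)CC)CC[C@H]1C(C)=CC[C@@H]2C(C)(C)CCC[C@]21C
F8 | step 21 | methyl (E)-6-hydroperoxy-2,6-dimethyl-8-[(5R,9S,10R)-11-nordrim-7-en-9-yl]oct-2-enoate, C6 epimers | COC(=O)/C(C)=C/CCC(C)(OO)CC[C@H]1C(C)=CC[C@@H]2C(C)(C)CCC[C@]21C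
F9 | step 18 | (3R,4S)-7,7-dimethoxy-4-[(2-methoxypropan-2-yl)peroxy]-3-methyloct-1-ene | C=C[C@@H](C)[C@@H](OOC(C)(C)OC)CCC(C)(OC)OC
F10 | step 10 | (5R,7S,10R)-9-[(trimethylsilyl)ethynyl]-11-nordrim-8-en-7-ol, OH anti to 10-CH3 | O[C@H]1C[C@@H]2C(C)(C)CCC[C@@]2(C)C(C#C[Si](C)(C)C)=C1C
F11 | step 10 | (7R)-N-allyl-N-(2-nitrobenzenesulfonyl)hydrazine, nitrogen on C7 syn to 10-CH3 | NN([C@@H]1C[C@@H]2C(C)(C)CCC[C@@]2(C)C(C#C[Si](C)(C)C)=C1C)S(=O)(=O)c1ccccc1[N+](=O)[O-]
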